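**Retrosynthetic overview** (ring A = benzo ring and ring B = furan of the benzofuran; ring C = arene and ring D = pyran of the chroman)
1. Target 24 ⇐ cleavage of two MOM ethers ⇐ dehydrogenation of ring C in tetrahydrochromenone 22.
2. 22 is cut at C4a–C5 and C8–C8a. Enone 15 supplies C5–C8. 6,6-Dimethyltetrahydropyran-2-one 19 supplies O1, C2 with both methyl groups, C3, C4, C4a and C8a, that is all six atoms of ring D, so the 5-aryl-7-oxygen pattern of ring C follows from connectivity and no resorcinol prenylation is needed.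
3. 15 ⇐ Wittig ⇐ aldehyde 13 ⇐ ester 11. The 2-methylbut-3-en-2-yl group at benzofuran C7 comes from an aromatic Claisen rearrangement of 6-O-prenyl ether 7, whose para position (C3a) is blocked by the ring fusion.
4. Ring B ⇐ annulation of salicylaldehyde 4 with ethyl bromoacetate; ring A is bought as 2,4,6-trihydroxybenzaldehyde; 19 ⇐ glutaric anhydride + MeMgBr.
5. Ring order: A (bought), B (step 3), D (step 9, as the lactone), C (step 10, with D opened and re-closed), then aromatisation of C (step 11).

Key step: step 10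

Remark on the chemistry: the target has no stereocentre. The two centres formed in step 10 (C4a, C5; racemic, trans assumed) are erased in step 11. 2,4,6-Trihydroxybenzaldehyde is taken as the commercial source of ring A.

Step 1
Reactants: 1 2,4,6-trihydroxybenzaldehyde; 2 1-bromo-3-methylbut-2-ene
Product: 3 2,6-dihydroxy-4-[(3-methylbut-2-en-1-yl)oxy]benzaldehyde
Conditions: K2CO3 (1.0 equiv), acetone, 25 °C
Reagents that add atoms: none
Why: Williamson ether synthesis; the 4-OH is para to the formyl group, not hydrogen-bonded and the most acidic, so one equivalent of base and bromide should alkylate it in preference to the two chelated ortho-hydroxyls.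

Step 2
Reactants: 3 2,6-dihydroxy-4-[(3-methylbut-2-en-1-yl)oxy]benzaldehyde
Product: 4 2-hydroxy-6-(methoxymethoxy)-4-[(3-methylbut-2-en-1-yl)oxy]benzaldehyde
Conditions: MOMCl (1.1 equiv), iPr2NEt, CH2Cl2, 0 °C
Reagents that add atoms: chloromethyl methyl ether, COCCl
Why: MOM ether formation; the two ortho-hydroxyls are equivalent, and once one is etherified the other is held in the hydrogen bond to the aldehyde, so the reaction should stop at mono-protection.

Step 3
Reactants: 4 2-hydroxy-6-(methoxymethoxy)-4-[(3-methylbut-2-en-1-yl)oxy]benzaldehyde; 5 ethyl bromoacetate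
Product: 7 ethyl 4-(methoxymethoxy)-6-[(3-methylbut-2-en-1-yl)oxy]-1-benzofuran-2-carboxylate, via aryloxyacetate 6 (not isolated)
Conditions: K2CO3, DMF, 25 → 110 °C
Reagents that add atoms: none
Why: Rap–Stoermer-type benzofuran annulation; O-alkylation of the unhindered phenoxide gives 6, whose ester enolate condenses with the ortho-formyl group (intramolecular aldol) and dehydrates to the aromatic furan.

Step 4
Reactants: 7 ethyl 4-(methoxymethoxy)-6-[(3-methylbut-2-en-1-yl)oxy]-1-benzofuran-2-carboxylate
Product: 10 ethyl 6-hydroxy-4-(methoxymethoxy)-7-(2-methylbut-3-en-2-yl)-1-benzofuran-2-carboxylate, via dienone 8 (not isolated), via acetate 9 (not isolated)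
Conditions: Ac2O, NaOAc, PhNEt2, 185 °C (sealed tube); then K2CO3, EtOH, 25 °C
Reagents that add atoms: none
Why: Aromatic Claisen rearrangement; with the para position ring-fused, the [3,3] shift can only reach C5 or C7, and C7 should win as the unhindered angular position next to the ring oxygen (as in 7-allyloxycoumarins), giving 8, which tautomerises and is acetylated in situ to 9 to prevent abnormal Claisen rearrangement and cyclisation before ethanolysis frees the phenol.

Step 5
Reactants: 10 ethyl 6-hydroxy-4-(methoxymethoxy)-7-(2-methylbut-3-en-2-yl)-1-benzofuran-2-carboxylate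
Product: 11 ethyl 4,6-bis(methoxymethoxy)-7-(2-methylbut-3-en-2-yl)-1-benzofuran-2-carboxylate
Conditions: NaH, DMF, 0 °C; then MOMCl, 0 → 25 °C
Reagents that add atoms: chloromethyl methyl ether, COCCl
Why: Williamson-type MOM protection; the hindered phenol is fully converted into its sodium phenoxide, the only nucleophile present, and the aryl ester has no acidic hydrogen.

Step 6
Reactants: 11 ethyl 4,6-bis(methoxymethoxy)-7-(2-methylbut-3-en-2-yl)-1-benzofuran-2-carboxylate
Product: 12 [4,6-bis(methoxymethoxy)-7-(2-methylbut-3-en-2-yl)-1-benzofuran-2-yl]methanol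
Conditions: LiAlH4, THF, 0 °C
Reagents that add atoms: none
Why: Hydride reduction of the ester to the primary alcohol; MOM ethers, the isolated alkene and the benzofuran are inert to LiAlH4.

Step 7
Reactants: 12 [4,6-bis(methoxymethoxy)-7-(2-methylbut-3-en-2-yl)-1-benzofuran-2-yl]methanol
Product: 13 4,6-bis(methoxymethoxy)-7-(2-methylbut-3-en-2-yl)-1-benzofuran-2-carbaldehyde
Conditions: MnO2, CH2Cl2, 25 °C
Reagents that add atoms: none
Why: MnO2 oxidation of a heterobenzylic alcohol, which should stop at the aldehyde and leave the alkene and acetals untouched.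

Step 8
Reactants: 13 4,6-bis(methoxymethoxy)-7-(2-methylbut-3-en-2-yl)-1-benzofuran-2-carbaldehyde; 14 1-(triphenyl-λ5-phosphanylidene)propan-2-one
Product: 15 (E)-4-[4,6-bis(methoxymethoxy)-7-(2-methylbut-3-en-2-yl)-1-benzofuran-2-yl]but-3-en-2-one
Conditions: PhMe, 90 °C
Reagents that add atoms: none
Why: Wittig olefination with a stabilised acyl ylide, which should give the E-enone and avoids the double condensation possible in an aldol reaction with acetone.

Step 9
Reactants: 16 glutaric anhydride
Product: 19 6,6-dimethyltetrahydro-2H-pyran-2-one, via keto acid 17 (not isolated), via hydroxy acid 18 (not isolated)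
Conditions: MeMgBr (2.2 equiv), THF, −20 → 25 °C; then 2 M HCl, 40 °C
Reagents that add atoms: methylmagnesium bromide, C[Mg]Br
Why: Grignard addition to a cyclic anhydride; the first equivalent opens the anhydride to the carboxylate of 17, the second adds to its ketone, and acidification lactonises the tertiary δ-hydroxy acid 18.

Step 10
Reactants: 15 (E)-4-[4,6-bis(methoxymethoxy)-7-(2-methylbut-3-en-2-yl)-1-benzofuran-2-yl]but-3-en-2-one; 19 6,6-dimethyltetrahydro-2H-pyran-2-one
Product: 22 rac-(4aR,5S)-5-[4,6-bis(methoxymethoxy)-7-(2-methylbut-3-en-2-yl)-1-benzofuran-2-yl]-2,2-dimethyl-3,4,4a,5-tetrahydro-2H-chromen-7(6H)-one, via keto lactone 20 (not isolated), via hydroxy dione 21 (not isolated)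
Conditions: LiN(iPr)2, THF, −78 °C (19); then 15, DMPU, −78 → 25 → 50 °C; AcOH; then PPTS (cat.), 4 Å MS, PhMe, 60 °C
Reagents that add atoms: none
Why: Proposed new method: the lithium enolate of 19 adds 1,4 to 15 (chroman C4a–C5) to give 20 as its enolate, amine-mediated proton transfer forms the methyl-side enolate, and this attacks the lactone carbonyl (C8–C8a) in a Claisen condensation that expels the tertiary alkoxide and ends as the lithium diketonate of 21, a thermodynamic sink that draws the reversible carbonyl adduct and all enolate isomers forward. The closest known reaction type is the consecutive Michael–Claisen synthesis of cyclohexane-1,3-diones from enones and malonate or ester enolates (the dimedone synthesis), which has not been shown with a lactone enolate whose ring is opened and transposed. Ring C closes by 6-exo-trig (enolexo) attack on the lactone carbonyl, and ring D is re-closed under PPTS by 6-exo-trig addition of the tertiary hydroxyl to the adjacent C8a carbonyl, the only one within reach of a six-membered ring, with loss of water to the vinylogous ester. C5 is set without control in the Michael step and C4a, α to a dione carbonyl, should equilibrate to the trans arrangement with both substituents equatorial; both centres are erased in step 11. The step needs conjugate over carbonyl addition and closure through the methyl-side enolate: the aldolate from 1,2-addition of an ester enolate reverts on warming (DMPU assists) while the conjugate adduct is consumed irreversibly, and the internal enolate could only form a four-membered ring. The MOM ethers, the benzofuran and the monosubstituted alkene are inert to the base and should survive the buffered acid.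

Step 11
Reactants: 22 rac-(4aR,5S)-5-[4,6-bis(methoxymethoxy)-7-(2-methylbut-3-en-2-yl)-1-benzofuran-2-yl]-2,2-dimethyl-3,4,4a,5-tetrahydro-2H-chromen-7(6H)-one
Product: 23 5-[4,6-bis(methoxymethoxy)-7-(2-methylbut-3-en-2-yl)-1-benzofuran-2-yl]-2,2-dimethyl-3,4-dihydro-2H-chromen-7-ol
Conditions: DDQ (1.05 equiv), 1,4-dioxane, 25 °C
Reagents that add atoms: none
Why: DDQ dehydrogenation of a cyclohexenone to a phenol; hydride abstraction from C5–H, activated by the electron-rich benzofuran, followed by loss of two protons aromatises ring C, and one equivalent at room temperature should spare the chroman C4 methylene.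

Step 12
Reactants: 23 5-[4,6-bis(methoxymethoxy)-7-(2-methylbut-3-en-2-yl)-1-benzofuran-2-yl]-2,2-dimethyl-3,4-dihydro-2H-chromen-7-ol
Product: 24 2-(7-hydroxy-2,2-dimethyl-3,4-dihydro-2H-chromen-5-yl)-7-(2-methylbut-3-en-2-yl)-1-benzofuran-4,6-diol
Conditions: 1 M HCl, MeOH, 40 °C
Reagents that add atoms: none
Why: Acid-catalysed acetal exchange with methanol (MOM ether cleavage); dilute acid at mild temperature should not protonate the monosubstituted alkene of the 2-methylbut-3-en-2-yl group.

**Compound list**
1 | 2,4,6-trihydroxybenzaldehyde | O=Cc1c(O)cc(O)cc1O | starting material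
2 | 1-bromo-3-methylbut-2-ene | CC(C)=CCBr | starting material
3 | 2,6-dihydroxy-4-[(3-methylbut-2-en-1-yl)oxy]benzaldehyde | O=Cc1c(O)cc(OCC=C(C)C)cc1O | intermediate
4 | 2-hydroxy-6-(methoxymethoxy)-4-[(3-methylbut-2-en-1-yl)oxy]benzaldehyde | O=Cc1c(O)cc(OCC=C(C)C)cc1OCOC | intermediate
5 | ethyl bromoacetate | CCOC(=O)CBr | starting material
6 | ethyl 2-{2-formyl-3-(methoxymethoxy)-5-[(3-methylbut-2-en-1-yl)oxy]phenoxy}acetate (not isolated) | CCOC(=O)COc1cc(OCC=C(C)C)cc(OCOC)c1C=O | intermediate
7 | ethyl 4-(methoxymethoxy)-6-[(3-methylbut-2-en-1-yl)oxy]-1-benzofuran-2-carboxylate | CCOC(=O)c1cc2c(OCOC)cc(OCC=C(C)C)cc2o1 | intermediate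
8 | ethyl 4-(methoxymethoxy)-7-(2-methylbut-3-en-2-yl)-6-oxo-6,7-dihydro-1-benzofuran-2-carboxylate (racemic, not isolated) | CCOC(=O)C1=CC2=C(O1)C(C(C)(C)C=C)C(=O)C=C2OCOC | intermediate
9 | ethyl 6-acetoxy-4-(methoxymethoxy)-7-(2-methylbut-3-en-2-yl)-1-benzofuran-2-carboxylate (not isolated) | CCOC(=O)c1cc2c(OCOC)cc(OC(C)=O)c(C(C)(C)C=C)c2o1 | intermediate
10 | ethyl 6-hydroxy-4-(methoxymethoxy)-7-(2-methylbut-3-en-2-yl)-1-benzofuran-2-carboxylate | CCOC(=O)c1cc2c(OCOC)cc(O)c(C(C)(C)C=C)c2o1 | intermediate
11 | ethyl 4,6-bis(methoxymethoxy)-7-(2-methylbut-3-en-2-yl)-1-benzofuran-2-carboxylate | CCOC(=O)c1cc2c(OCOC)cc(OCOC)c(C(C)(C)C=C)c2o1 | intermediate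
12 | [4,6-bis(methoxymethoxy)-7-(2-methylbut-3-en-2-yl)-1-benzofuran-2-yl]methanol | OCc1cc2c(OCOC)cc(OCOC)c(C(C)(C)C=C)c2o1 | intermediate
13 | 4,6-bis(methoxymethoxy)-7-(2-methylbut-3-en-2-yl)-1-benzofuran-2-carbaldehyde | O=Cc1cc2c(OCOC)cc(OCOC)c(C(C)(C)C=C)c2o1 | intermediate
14 | 1-(triphenyl-λ5-phosphanylidene)propan-2-one | CC(=O)C=P(c1ccccc1)(c1ccccc1)c1ccccc1 | starting material
15 | (E)-4-[4,6-bis(methoxymethoxy)-7-(2-methylbut-3-en-2-yl)-1-benzofuran-2-yl]but-3-en-2-one | C=CC(C)(C)c1c(OCOC)cc(OCOC)c2cc(/C=C/C(C)=O)oc12 | intermediate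
16 | glutaric anhydride | O=C1CCCC(=O)O1 | starting material
17 | 5-oxohexanoic acid (as its bromomagnesium carboxylate, not isolated) | CC(=O)CCCC(=O)O | intermediate
18 | 5-hydroxy-5-methylhexanoic acid (not isolated) | CC(C)(O)CCCC(=O)O | intermediate
19 | 6,6-dimethyltetrahydro-2H-pyran-2-one | CC1(C)CCCC(=O)O1 | intermediate
20 | 3-{1-[4,6-bis(methoxymethoxy)-7-(2-methylbut-3-en-2-yl)-1-benzofuran-2-yl]-3-oxobutyl}-6,6-dimethyltetrahydro-2H-pyran-2-one (mixture of diastereomers, formed as its lithium enolate, not isolated) | C=CC(C)(C)c1c(OCOC)cc(OCOC)c2cc(C(CC(C)=O)C3CCC(C)(C)OC3=O)oc12 | intermediate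
21 | rac-(4R,5S)-5-[4,6-bis(methoxymethoxy)-7-(2-methylbut-3-en-2-yl)-1-benzofuran-2-yl]-4-(3-hydroxy-3-methylbutyl)cyclohexane-1,3-dione (trans, one enantiomer drawn, not isolated) | O=C1CC(=O)[C@H](CCC(C)(C)O)[C@@H](c2cc3c(OCOC)cc(OCOC)c(C(C)(C)C=C)c3o2)C1 | intermediate
22 | rac-(4aR,5S)-5-[4,6-bis(methoxymethoxy)-7-(2-methylbut-3-en-2-yl)-1-benzofuran-2-yl]-2,2-dimethyl-3,4,4a,5-tetrahydro-2H-chromen-7(6H)-one (trans, one enantiomer drawn) | O=C1C=C2OC(C)(C)CC[C@@H]2[C@@H](c2cc3c(OCOC)cc(OCOC)c(C(C)(C)C=C)c3o2)C1 | intermediate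
23 | 5-[4,6-bis(methoxymethoxy)-7-(2-methylbut-3-en-2-yl)-1-benzofuran-2-yl]-2,2-dimethyl-3,4-dihydro-2H-chromen-7-ol | C=CC(C)(C)c1c(OCOC)cc(OCOC)c2cc(-c3cc(O)cc4c3CCC(C)(C)O4)oc12 | intermediate
24 | 2-(7-hydroxy-2,2-dimethyl-3,4-dihydro-2H-chromen-5-yl)-7-(2-methylbut-3-en-2-yl)-1-benzofuran-4,6-diol (achiral) | C=CC(C)(C)c1c(O)cc(O)c2cc(-c3cc(O)cc4c3CCC(C)(C)O4)oc12 | target

**Step count**
Total: 12 steps. Longest linear sequence: 11 steps (steps 1–8 and 10–12, from compound 1); the lactone branch is step 9.

**Steps most likely to fail**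

Step 10 (proposed new method). The lactone enolate may add to the ketone carbonyl or take a proton from the enone methyl group, so that the enone oligomerises instead of entering the cascade; the Claisen closure may also stall after the conjugate addition. The fallback divides the cascade into known reactions. It sets out from 19 and 15 and comes back to the route at 22. Lactone 19 would be silylated (LiN(iPr)2, Me3SiCl, THF, −78 °C) to the silyl ketene acetal trimethyl[(2,2-dimethyl-3,4-dihydro-2H-pyran-6-yl)oxy]silane F1. Fluoride-catalysed Mukaiyama–Michael addition of F1 to 15 (tris(dimethylamino)sulfonium difluorotrimethylsilicate cat., THF, −78 → 0 °C) should give the silyl enol ether 3-{1-[4,6-bis(methoxymethoxy)-7-(2-methylbut-3-en-2-yl)-1-benzofuran-2-yl]-3-[(trimethylsilyl)oxy]but-2-en-1-yl}-6,6-dimethyltetrahydro-2H-pyran-2-one F2. Mild aqueous work-up would convert F2 into keto lactone 20, now isolated. A separate intramolecular Claisen condensation (KOtBu, THF, 0 → 25 °C) would give 21, and PPTS in toluene would close it to 22.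

Step 4. The [3,3] shift may go to C5 in competition with C7, and at 185 °C the prenyl group may be lost or the ortho-allyl phenol may rearrange further. The fallback fixes the regiochemistry by symmetry. It sets out from 3 and comes back at 11. Heating 3 (PhNEt2, 180 °C) would rearrange the 4-O-prenyl ether into either of two equivalent ortho positions, with the para position blocked by the formyl group, to give 2,4,6-trihydroxy-3-(2-methylbut-3-en-2-yl)benzaldehyde F3. MOMCl (2.1 equiv) and iPr2NEt should protect the two less hindered hydroxyls and leave the chelated one next to the quaternary carbon free, giving 2-hydroxy-4,6-bis(methoxymethoxy)-3-(2-methylbut-3-en-2-yl)benzaldehyde F4. Annulation with 5 (K2CO3, DMF, 110 °C) would pass through ethyl 2-[2-formyl-3,5-bis(methoxymethoxy)-6-(2-methylbut-3-en-2-yl)phenoxy]acetate F5 and close to 11.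

Step 11. The quinone may go on to abstract hydride from the chroman C4 methylene of the product phenol, which is para to the new hydroxyl, or oxidise the electron-rich benzofuran. The fallback uses enolate chemistry instead of a quinone. It sets out from 22 and comes back at 23. Kinetic deprotonation at C6 (LiN(iPr)2, THF, −78 °C) and trapping with PhSeCl would give 5-[4,6-bis(methoxymethoxy)-7-(2-methylbut-3-en-2-yl)-1-benzofuran-2-yl]-2,2-dimethyl-6-(phenylselanyl)-3,4,4a,5-tetrahydro-2H-chromen-7(6H)-one F6 (4a,5-trans, epimers at C6). Oxidation (H2O2, pyridine, CH2Cl2, 0 → 25 °C) should trigger syn-elimination toward C5, and tautomerisation of the ring would give 23.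

**Further compounds**
F1 | step 10 | trimethyl[(2,2-dimethyl-3,4-dihydro-2H-pyran-6-yl)oxy]silane | CC1(C)CCC=C(O[Si](C)(C)C)O1
F2 | step 10 | 3-{1-[4,6-bis(methoxymethoxy)-7-(2-methylbut-3-en-2-yl)-1-benzofuran-2-yl]-3-[(trimethylsilyl)oxy]but-2-en-1-yl}-6,6-dimethyltetrahydro-2H-pyran-2-one (mixture of isomers) | C=CC(C)(C)c1c(OCOC)cc(OCOC)c2cc(C(C=C(C)O[Si](C)(C)C)C3CCC(C)(C)OC3=O)oc12
F3 | step 4 | 2,4,6-trihydroxy-3-(2-methylbut-3-en-2-yl)benzaldehyde | O=Cc1c(O)cc(O)c(C(C)(C)C=C)c1O
F4 | step 4 | 2-hydroxy-4,6-bis(methoxymethoxy)-3-(2-methylbut-3-en-2-yl)benzaldehyde | O=Cc1c(OCOC)cc(OCOC)c(C(C)(C)C=C)c1O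
F5 | step 4 | ethyl 2-[2-formyl-3,5-bis(methoxymethoxy)-6-(2-methylbut-3-en-2-yl)phenoxy]acetate | CCOC(=O)COc1c(C=O)c(OCOC)cc(OCOC)c1C(C)(C)C=C
F6 | step 11 | 5-[4,6-bis(methoxymethoxy)-7-(2-methylbut-3-en-2-yl)-1-benzofuran-2-yl]-2,2-dimethyl-6-(phenylselanyl)-3,4,4a,5-tetrahydro-2H-chromen-7(6H)-one (4a,5-trans, epimers at C6) | O=C1C=C2OC(C)(C)CC[C@@H]2[C@@H](c2cc3c(OCOC)cc(OCOC)c(C(C)(C)C=C)c3o2)C1[Se]c1ccccc1
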